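**Retrosynthetic overview** (O1, C2–C5 are oxolane locants of the target, not compound numbers)
- The nine-membered ring is opened at its Z-alkene (ring-closing metathesis, last step). The exocyclic methylene/allyl unit goes back to a methyl ketone (enol triflate, Stille allylation), and the palmitate to a CH2OH released from a temporary lactone.
- The oxolane (C2 = quaternary carbon with dienyl and CH2O-acyl, C3/C4 = ring-fusion carbons, C5 = OCH2) is made by formal insertion of formaldehyde into the ring-fusion C–C bond of a cyclopropane: a 1-acetyl-5-dienyl-3-oxabicyclo[3.1.0]hexan-2-one is expanded to a 3,6-dioxabicyclo[3.2.1]octan-2-one under zerovalent palladium, forming C4–C5 and O1–C2 together.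
- Enabling feature: C2 is a tertiary allylic (dienyl) ether carbon and C4 is alpha to the sp2 carbon of the nine-membered ring (carried as a ketone), so C4–C3–C2 is a latent 1,3-zwitterion that a vinylcyclopropane can store. The CH2O-acyl branch on C2 lets a lactone tie C2 to C4 and relay the configuration of C3 to C2.
- The cyclopropane comes from asymmetric intramolecular cyclopropanation of the diazoacetoacetate of a (Z)-2-dienyl allylic alcohol, built from (S)-linalool (carbinol stereocentre, its vinyl group, two ring CH2 groups), CBr4, a dienyl boronate and formaldehyde.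
- Ring order: cyclopropane and γ-lactone (step 9, both temporary), oxolane (step 10), lactone excised (step 11), nine-membered carbocycle (step 16).

Key step: step 10

Remark (assumption on the chemistry): commercial (S)-(+)-linalool is taken at high enantiomeric purity. The hand of the cobalt porphyrin in step 9 is the one that gives 17 as drawn (to be fixed on a model substrate); any minor series epimeric at the chain-bearing cyclopropane carbon is diastereomeric through the linalool stereocentre and would be removed by chromatography at 18.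

**Step 1**
Reactants: 1 (S)-(+)-linalool
Product: 2 (3S)-3,7-dimethyl-3-(triethylsilyloxy)octa-1,6-diene
Conditions: Et3SiOTf, 2,6-lutidine, CH2Cl2, −78 to 0 °C
Reagents that add atoms: triethylsilyl trifluoromethanesulfonate, CC[Si](CC)(CC)OS(=O)(=O)C(F)(F)F
Why: Silyl triflate/lutidine silylation of a hindered tertiary allylic alcohol; the stereocentre is not touched.

**Step 2**
Reactants: 2 (3S)-3,7-dimethyl-3-(triethylsilyloxy)octa-1,6-diene
Product: 4 (4S)-4-methyl-4-(triethylsilyloxy)hex-5-enal, via secondary ozonide 3 (not isolated)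
Conditions: O3 (1 equiv, Sudan red 7B end-point), CH2Cl2, −78 °C; then PPh3, −78 °C to rt
Reagents that add atoms: ozone, [O-][O+]=O
Why: Chemoselective ozonolysis; the electron-rich trisubstituted alkene should react far faster than the hindered vinyl group beside the silyloxy carbon, and reductive work-up gives the aldehyde.

**Step 3**
Reactants: 4 (4S)-4-methyl-4-(triethylsilyloxy)hex-5-enal
Product: 5 (3S)-7,7-dibromo-3-methyl-3-(triethylsilyloxy)hepta-1,6-diene
Conditions: CBr4, PPh3, 2,6-lutidine, CH2Cl2, 0 °C
Reagents that add atoms: tetrabromomethane, BrC(Br)(Br)Br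
Why: Ramirez dibromo-olefination of an aldehyde (first stage of the Corey–Fuchs sequence), buffered so that the silyl ether survives.

**Step 4**
Reactants: 6 bis(4,4,5,5-tetramethyl-1,3,2-dioxaborolan-2-yl)methane; 7 3-methylbut-2-enal
Product: 9 (E)-4,4,5,5-tetramethyl-2-(4-methylpenta-1,3-dien-1-yl)-1,3,2-dioxaborolane, via lithiated diborylmethane 8 (not isolated)
Conditions: 6, lithium 2,2,6,6-tetramethylpiperidide, THF, 0 °C; then 7, −78 °C to rt
Reagents that add atoms: none
Why: Boron–Wittig olefination; the α-boryl carbanion adds 1,2 to the enal and syn-eliminates borate, which should give the trans-alkenyl boronate.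

**Step 5**
Reactants: 5 (3S)-7,7-dibromo-3-methyl-3-(triethylsilyloxy)hepta-1,6-diene; 9 (E)-dienyl pinacol boronate
Product: 10 (3S,6Z,8E)-7-bromo-3,11-dimethyl-3-(triethylsilyloxy)dodeca-1,6,8,10-tetraene
Conditions: Pd2(dba)3 (2.5 mol %), tri(2-furyl)phosphine, Cs2CO3, 1,4-dioxane/H2O, 60 °C
Reagents that add atoms: none
Why: Stereoselective Suzuki–Miyaura mono-coupling of a 1,1-dibromoalkene; oxidative addition should occur at the less hindered C–Br bond trans to the chain, so the dienyl group enters trans and the remaining bromine stays cis to the chain.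

**Step 6**
Reactants: 10 (3S,6Z,8E)-7-bromo-3,11-dimethyl-3-(triethylsilyloxy)dodeca-1,6,8,10-tetraene; 11 formaldehyde
Product: 13 (2Z,3E)-6-methyl-2-[(4S)-4-methyl-4-(triethylsilyloxy)hex-5-en-1-ylidene]hepta-3,5-dien-1-ol, via alkenyllithium 12 (not isolated)
Conditions: t-BuLi (2.1 equiv), Et2O, −78 °C; then CH2O gas (from cracked paraformaldehyde), −78 to 0 °C; aq. NH4Cl
Reagents that add atoms: none
Why: Bromine–lithium exchange with retention of alkene geometry, then hydroxymethylation of the alkenyllithium, places CH2OH cis to the chain (Z-allylic alcohol).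

**Step 7**
Reactants: 13 (2Z,3E)-dienyl allylic alcohol; 14 2,2,6-trimethyl-4H-1,3-dioxin-4-one
Product: 15 acetoacetate (3-oxobutanoate) of alcohol 13
Conditions: toluene, 110 °C (acetone distilled off)
Reagents that add atoms: none
Why: Acetoacetylation by acetylketene released from the dioxinone in a thermal retro-[4+2]; the triene has an E central double bond and cannot electrocyclise at this temperature.

**Step 8**
Reactants: 15 acetoacetate of alcohol 13
Product: 16 2-diazo-3-oxobutanoate of alcohol 13
Conditions: 4-acetamidobenzenesulfonyl azide, Et3N, MeCN, 0 °C to rt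
Reagents that add atoms: 4-acetamidobenzenesulfonyl azide, CC(=O)Nc1ccc(cc1)S(=O)(=O)N=[N+]=[N-]
Why: Regitz diazo transfer to the active methylene of a β-keto ester.

**Step 9**
Reactants: 16 2-diazo-3-oxobutanoate of alcohol 13
Product: 17 (1R,5S,6R)-1-acetyl-5-[(1E)-4-methylpenta-1,3-dien-1-yl]-6-[(3S)-3-methyl-3-(triethylsilyloxy)pent-4-en-1-yl]-3-oxabicyclo[3.1.0]hexan-2-one
Conditions: [Co(3,5-DitBu-ChenPhyrin)] (D2-symmetric chiral amidoporphyrin complex of divalent cobalt, 2 mol %), toluene, rt to 40 °C
Reagents that add atoms: none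
Why: Asymmetric intramolecular cyclopropanation of an allyl α-acyldiazoacetate (metalloradical carbene transfer) at the proximal alkene, the only one that gives a five-membered lactone; the catalyst selects the alkene face and so sets the chain-bearing carbon C6, the lactone enforces cis fusion at C1/C5, the chain is expected endo from the Z-alkene, and the exo C1/C5 epimer would feed the same zwitterion in step 10.

**Step 10**
Reactants: 17 (1R,5S,6R)-1-acetyl-5-dienyl-6-alkyl-3-oxabicyclo[3.1.0]hexan-2-one; 11 formaldehyde
Product: 18 (1R,5R,8S)-1-acetyl-5-[(1E)-4-methylpenta-1,3-dien-1-yl]-8-[(3S)-3-methyl-3-(triethylsilyloxy)pent-4-en-1-yl]-3,6-dioxabicyclo[3.2.1]octan-2-one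
Conditions: Pd2(dba)3 (2.5 mol %), dppe (6 mol %), CH2O (5 equiv, THF solution from cracked paraformaldehyde), THF, 0 to 40 °C
Reagents that add atoms: none
Why: Proposed new method: zerovalent palladium should ionise the strained C1–C5 bond of 17 anti to the dienyl π-system to give a zwitterion (β-keto-lactone enolate at the future ring-fusion carbon, η3-allyl palladium at the future quaternary ether carbon), whose enolate carbon adds to formaldehyde and whose new alkoxide then attacks the allyl terminus; the closest known reaction is the palladium-catalysed formal [3+2] cycloaddition of 2-vinylcyclopropane-1,1-dicarbonyl compounds with aldehydes, not yet shown for a ring-fused cyclopropane lactone with a fully substituted donor carbon or for formaldehyde. The oxolane closes by 5-exo allylic etherification (oxygen onto the ring-embedded allyl terminus, the rest of the diene staying outside the ring). The acetyl-bearing quaternary centre C1 is set by addition of formaldehyde to the enolate face anti to the side chain on the neighbouring carbon, the only stereocentre that survives ionisation. The quaternary ether centre C5 is then fixed by the lactone tether, because the CH2–O bridge can only span the face that carries the hydroxymethyl arm (net retention by double inversion at palladium). The step needs O-attack at the ring terminus rather than at the distal diene carbons, and no collapse of the zwitterion by intramolecular O- or C-allylation; the tether secures both, since every alternative closure would place a double bond at a bridgehead of a small bicycle (Bredt's rule). The zwitterion should therefore only revert to 17 or be trapped by formaldehyde.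

**Step 11**
Reactants: 18 (1R,5R,8S)-1-acetyl-3,6-dioxabicyclo[3.2.1]octan-2-one
Product: 20 1-[(3S,4S,5R)-5-(hydroxymethyl)-5-[(1E)-4-methylpenta-1,3-dien-1-yl]-4-[(3S)-3-methyl-3-(triethylsilyloxy)pent-4-en-1-yl]oxolan-3-yl]ethan-1-one, via β-keto acid 19 (not isolated)
Conditions: LiOH, THF/H2O, 0 °C to rt; then AcOH to pH 5, 40 °C; then K2CO3, MeOH, rt
Reagents that add atoms: none
Why: Saponification of the strained bridged lactone, decarboxylation of the resulting β-keto acid, and base equilibration alpha to the ketone, which should place the acetyl group trans to the neighbouring side chain (the thermodynamic 3,4-trans oxolane).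

**Step 12**
Reactants: 20 hydroxy methyl ketone
Product: 21 [(2R,3S,4S)-4-acetyl-2-[(1E)-4-methylpenta-1,3-dien-1-yl]-3-[(3S)-3-methyl-3-(triethylsilyloxy)pent-4-en-1-yl]oxolan-2-yl]methyl hexadecanoate
Conditions: hexadecanoyl chloride, pyridine, DMAP (cat.), CH2Cl2, 0 °C to rt
Reagents that add atoms: hexadecanoyl chloride, CCCCCCCCCCCCCCCC(Cl)=O
Why: DMAP-catalysed acylation of the only free (primary) hydroxyl group.

**Step 13**
Reactants: 21 keto palmitate
Product: 23 [(2R,3S,4S)-2-[(1E)-4-methylpenta-1,3-dien-1-yl]-3-[(3S)-3-methyl-3-(triethylsilyloxy)pent-4-en-1-yl]-4-[1-(trifluoromethanesulfonyloxy)ethenyl]oxolan-2-yl]methyl hexadecanoate, via potassium enolate 22 (not isolated)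
Conditions: KN(SiMe3)2 (1.05 equiv), THF, −78 °C; then PhNTf2, −78 to 0 °C
Reagents that add atoms: N-phenylbis(trifluoromethanesulfonimide), O=S(=O)(N(c1ccccc1)S(=O)(=O)C(F)(F)F)C(F)(F)F
Why: Kinetic deprotonation of the methyl ketone at the unhindered methyl group (more acidic than the ester and faster than the ring methine) and O-triflation give the terminal enol triflate without touching the ring stereocentre.

**Step 14**
Reactants: 23 enol triflate
Product: 24 [(2R,3S,4R)-2-[(1E)-4-methylpenta-1,3-dien-1-yl]-3-[(3S)-3-methyl-3-(triethylsilyloxy)pent-4-en-1-yl]-4-(penta-1,4-dien-2-yl)oxolan-2-yl]methyl hexadecanoate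
Conditions: allyltributylstannane, Pd(PPh3)4 (5 mol %), LiCl, THF, 60 °C
Reagents that add atoms: allyltributylstannane, C=CC[Sn](CCCC)(CCCC)CCCC
Why: Stille coupling of a vinyl triflate with an allylstannane installs the exocyclic methylene and the skipped diene in one step under neutral conditions.

**Step 15**
Reactants: 24 silyl-protected tetraene
Product: 25 [(2R,3S,4R)-3-[(3S)-3-hydroxy-3-methylpent-4-en-1-yl]-2-[(1E)-4-methylpenta-1,3-dien-1-yl]-4-(penta-1,4-dien-2-yl)oxolan-2-yl]methyl hexadecanoate
Conditions: Bu4NF, AcOH (1:1), THF, 0 °C to rt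
Reagents that add atoms: none
Why: Buffered fluoride cleavage of the tertiary triethylsilyl ether, which should spare the palmitate and the acid-sensitive tertiary dienyl ether; the free allylic hydroxyl also makes the vinyl group a better metathesis partner.

**Step 16**
Reactants: 25 free tertiary allylic alcohol
Product: 26 CNP0150666.1 (target)
Conditions: RuCl2(=CHPh)(H2IMes)(PCy3) (second-generation Grubbs catalyst, 10 mol %), 1,4-benzoquinone (20 mol %), CH2Cl2 (1 mM), 40 °C
Reagents that add atoms: none
Why: Ring-closing metathesis between the two terminal monosubstituted alkenes (allyl group and vinyl carbinol) on trans-disposed arms of the oxolane; the nine-membered ring can only hold the Z-alkene, and the internal side-chain diene (flanked by a quaternary carbon) should be much less reactive.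

**Compound list**
1 | (S)-(+)-linalool, (3S)-3,7-dimethylocta-1,6-dien-3-ol | C=C[C@@](C)(O)CCC=C(C)C | starting material
2 | (3S)-3,7-dimethyl-3-(triethylsilyloxy)octa-1,6-diene | C=C[C@@](C)(O[Si](CC)(CC)CC)CCC=C(C)C | intermediate
3 | secondary ozonide of 2: 3,3-dimethyl-5-[(3S)-3-methyl-3-(triethylsilyloxy)pent-4-en-1-yl]-1,2,4-trioxolane (mixture at the ring CH) | C=C[C@@](C)(O[Si](CC)(CC)CC)CCC1OOC(C)(C)O1 | intermediate
4 | (4S)-4-methyl-4-(triethylsilyloxy)hex-5-enal | C=C[C@@](C)(O[Si](CC)(CC)CC)CCC=O | intermediate
5 | (3S)-7,7-dibromo-3-methyl-3-(triethylsilyloxy)hepta-1,6-diene | C=C[C@@](C)(O[Si](CC)(CC)CC)CCC=C(Br)Br | intermediate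
6 | bis(4,4,5,5-tetramethyl-1,3,2-dioxaborolan-2-yl)methane | CC1(C)OB(CB2OC(C)(C)C(C)(C)O2)OC1(C)C | starting material
7 | 3-methylbut-2-enal | CC(C)=CC=O | starting material
8 | [bis(4,4,5,5-tetramethyl-1,3,2-dioxaborolan-2-yl)methyl]lithium | [Li]C(B1OC(C)(C)C(C)(C)O1)B1OC(C)(C)C(C)(C)O1 | intermediate
9 | (E)-4,4,5,5-tetramethyl-2-(4-methylpenta-1,3-dien-1-yl)-1,3,2-dioxaborolane | CC(C)=C/C=C/B1OC(C)(C)C(C)(C)O1 | intermediate
10 | (3S,6Z,8E)-7-bromo-3,11-dimethyl-3-(triethylsilyloxy)dodeca-1,6,8,10-tetraene | C=C[C@@](C)(O[Si](CC)(CC)CC)CC/C=C(Br)/C=C/C=C(C)C | intermediate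
11 | formaldehyde (monomer from paraformaldehyde) | C=O | starting material
12 | alkenyllithium from 10 (lithium in place of bromine, geometry retained) | C=C[C@@](C)(O[Si](CC)(CC)CC)CC/C=C([Li])/C=C/C=C(C)C | intermediate
13 | (2Z,3E)-6-methyl-2-[(4S)-4-methyl-4-(triethylsilyloxy)hex-5-en-1-ylidene]hepta-3,5-dien-1-ol | C=C[C@@](C)(O[Si](CC)(CC)CC)CC/C=C(CO)/C=C/C=C(C)C | intermediate
14 | 2,2,6-trimethyl-4H-1,3-dioxin-4-one | CC1=CC(=O)OC(C)(C)O1 | starting material
15 | 3-oxobutanoate (acetoacetate) of 13 | C=C[C@@](C)(O[Si](CC)(CC)CC)CC/C=C(COC(=O)CC(C)=O)/C=C/C=C(C)C | intermediate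
16 | 2-diazo-3-oxobutanoate of 13 | C=C[C@@](C)(O[Si](CC)(CC)CC)CC/C=C(COC(=O)C(=[N+]=[N-])C(C)=O)/C=C/C=C(C)C | intermediate
17 | (1R,5S,6R)-1-acetyl-5-[(1E)-4-methylpenta-1,3-dien-1-yl]-6-[(3S)-3-methyl-3-(triethylsilyloxy)pent-4-en-1-yl]-3-oxabicyclo[3.1.0]hexan-2-one (side chain endo, cis to the lactone CH2) | C=C[C@@](C)(O[Si](CC)(CC)CC)CC[C@H]1[C@]2(C(C)=O)[C@@]1(/C=C/C=C(C)C)COC2=O | intermediate
18 | (1R,5R,8S)-1-acetyl-5-[(1E)-4-methylpenta-1,3-dien-1-yl]-8-[(3S)-3-methyl-3-(triethylsilyloxy)pent-4-en-1-yl]-3,6-dioxabicyclo[3.2.1]octan-2-one (side chain syn to the lactone bridge) | C=C[C@@](C)(O[Si](CC)(CC)CC)CC[C@H]1[C@]2(C(C)=O)CO[C@@]1(/C=C/C=C(C)C)COC2=O | intermediate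
19 | (3R,4S,5R)-3-acetyl-5-(hydroxymethyl)-5-[(1E)-4-methylpenta-1,3-dien-1-yl]-4-[(3S)-3-methyl-3-(triethylsilyloxy)pent-4-en-1-yl]oxolane-3-carboxylic acid | C=C[C@@](C)(O[Si](CC)(CC)CC)CC[C@H]1[C@](C(=O)O)(C(C)=O)CO[C@@]1(/C=C/C=C(C)C)CO | intermediate
20 | 1-[(3S,4S,5R)-5-(hydroxymethyl)-5-[(1E)-4-methylpenta-1,3-dien-1-yl]-4-[(3S)-3-methyl-3-(triethylsilyloxy)pent-4-en-1-yl]oxolan-3-yl]ethan-1-one | C=C[C@@](C)(O[Si](CC)(CC)CC)CC[C@H]1[C@H](C(C)=O)CO[C@@]1(/C=C/C=C(C)C)CO | intermediate
21 | [(2R,3S,4S)-4-acetyl-2-[(1E)-4-methylpenta-1,3-dien-1-yl]-3-[(3S)-3-methyl-3-(triethylsilyloxy)pent-4-en-1-yl]oxolan-2-yl]methyl hexadecanoate | C=C[C@@](C)(O[Si](CC)(CC)CC)CC[C@H]1[C@H](C(C)=O)CO[C@@]1(/C=C/C=C(C)C)COC(=O)CCCCCCCCCCCCCCC | intermediate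
22 | potassium enolate of 21 (kinetic, at the acetyl methyl group) | C=C[C@@](C)(O[Si](CC)(CC)CC)CC[C@H]1[C@H](C(=C)O[K])CO[C@@]1(/C=C/C=C(C)C)COC(=O)CCCCCCCCCCCCCCC | intermediate
23 | [(2R,3S,4S)-2-[(1E)-4-methylpenta-1,3-dien-1-yl]-3-[(3S)-3-methyl-3-(triethylsilyloxy)pent-4-en-1-yl]-4-[1-(trifluoromethanesulfonyloxy)ethenyl]oxolan-2-yl]methyl hexadecanoate | C=C[C@@](C)(O[Si](CC)(CC)CC)CC[C@H]1[C@H](C(=C)OS(=O)(=O)C(F)(F)F)CO[C@@]1(/C=C/C=C(C)C)COC(=O)CCCCCCCCCCCCCCC | intermediate
24 | [(2R,3S,4R)-2-[(1E)-4-methylpenta-1,3-dien-1-yl]-3-[(3S)-3-methyl-3-(triethylsilyloxy)pent-4-en-1-yl]-4-(penta-1,4-dien-2-yl)oxolan-2-yl]methyl hexadecanoate | C=C[C@@](C)(O[Si](CC)(CC)CC)CC[C@H]1[C@H](C(=C)CC=C)CO[C@@]1(/C=C/C=C(C)C)COC(=O)CCCCCCCCCCCCCCC | intermediate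
25 | [(2R,3S,4R)-3-[(3S)-3-hydroxy-3-methylpent-4-en-1-yl]-2-[(1E)-4-methylpenta-1,3-dien-1-yl]-4-(penta-1,4-dien-2-yl)oxolan-2-yl]methyl hexadecanoate | C=C[C@@](C)(O)CC[C@H]1[C@H](C(=C)CC=C)CO[C@@]1(/C=C/C=C(C)C)COC(=O)CCCCCCCCCCCCCCC | intermediate
26 | CNP0150666.1: trans-fused oxolane/cyclononene with Z ring alkene, (S)-tertiary carbinol, exocyclic methylene, (E)-4-methylpenta-1,3-dienyl and palmitoyloxymethyl on the quaternary ether carbon | C=C1C/C=C\[C@@](C)(O)CC[C@H]2[C@H]1CO[C@@]2(/C=C/C=C(C)C)COC(=O)CCCCCCCCCCCCCCC | target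

**Summary**
Total step count: 16. Longest linear sequence: 15 steps (steps 1–3 and 5–16, from linalool); step 4 is a one-step side branch.

**Steps most likely to fail**

Step 10 (proposed new method). The zwitterion may re-close to 17 faster than it captures formaldehyde, which also oligomerises, or formaldehyde may add to the enolate face syn to the side chain so that ring closure gives the epimeric bridged ether. The fallback sets out from 17 and returns at 18 in three reactions of known type. Palladium-catalysed 1,5-addition of acetic acid (Pd(PPh3)4, AcOH, THF) would open the vinylcyclopropane to the six-membered keto lactone with an allylic acetate in the side chain, the ring-opened allylic acetate F1 (acetate regio- and stereoisomers all ionise to the same allyl complex later). Base-catalysed hydroxymethylation of its β-keto-lactone methine with aqueous formaldehyde (Et3N cat., THF) would give the hydroxymethyl keto lactone F2 under equilibrating aldol conditions, where the facial outcome can be checked and the diastereomers separated. Intramolecular Tsuji–Trost allylic etherification (Pd2(dba)3, dppe, THF) would then close the oxolane to 18.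

Step 9. The catalyst may discriminate the alkene faces poorly at the chain-bearing carbon, or the carbene may be transferred to the remote double bonds of the triene, or a stepwise radical pathway may divert the delocalised intermediate. The fallback sets out from 16 and returns at 17. Deacetylation of 16 (LiOH, H2O/THF) would give the allyl diazoacetate F3. This would be cyclised with the dirhodium carboxamidate Rh2(5S-MEPY)4 (dirhodium tetrakis[methyl 2-oxopyrrolidine-5(S)-carboxylate], or its antipode as required), a concerted carbenoid addition that is best precedented for Z-alkenes, to the acetyl-free cyclopropane lactone F4. Deprotonation at the lactone α-bridgehead (LiN(SiMe3)2, THF, −78 °C) and C-acetylation with 1-acetylimidazole on the only accessible exo face would give 17.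

Step 16. The ruthenium carbene may engage the internal double bond of the conjugated side-chain diene (truncation or seven-membered ring formation), or intermolecular metathesis may outrun closure of the strained nine-membered ring. The fallback sets out from 25 and returns at 26, and addresses only the first of these. The conjugated diene would be masked as its tricarbonyliron complex F5 with Fe(CO)3(benzylideneacetone) in toluene at 45 °C; zerovalent iron binds the 1,3-diene and not the isolated or skipped alkenes, and both planar-chiral diastereomers are usable. Ring-closing metathesis with the second-generation Grubbs catalyst would then give the complexed macrocycle F6, and oxidative decomplexation with Me3NO in acetone would release 26.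

**Further compounds**
F1 | step 10 | ring-opened allylic acetate: (4S)-3-acetyl-5-(2-acetoxy-4-methylpent-3-en-1-ylidene)-4-[(3S)-3-methyl-3-(triethylsilyloxy)pent-4-en-1-yl]oxan-2-one (mixture at C3, at the acetate carbon and in alkene geometry) | C=C[C@@](C)(O[Si](CC)(CC)CC)CC[C@H]1C(C(C)=O)C(=O)OCC1=CC(OC(C)=O)C=C(C)C
F2 | step 10 | hydroxymethyl keto lactone: 3-hydroxymethyl derivative of F1 with CH2OH anti to the side chain | C=C[C@@](C)(O[Si](CC)(CC)CC)CC[C@H]1[C@@](CO)(C(C)=O)C(=O)OCC1=CC(OC(C)=O)C=C(C)C
F3 | step 9 | allyl diazoacetate: diazoacetate of alcohol 13 | C=C[C@@](C)(O[Si](CC)(CC)CC)CC/C=C(COC(=O)C=[N+]=[N-])/C=C/C=C(C)C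
F4 | step 9 | acetyl-free cyclopropane lactone: 5-[(1E)-4-methylpenta-1,3-dien-1-yl]-6-[(3S)-3-methyl-3-(triethylsilyloxy)pent-4-en-1-yl]-3-oxabicyclo[3.1.0]hexan-2-one, configuration as in 17 with H in place of acetyl | C=C[C@@](C)(O[Si](CC)(CC)CC)CC[C@H]1[C@@H]2[C@@]1(/C=C/C=C(C)C)COC2=O
F5 | step 16 | tricarbonyliron complex of 25 (η4 on the side-chain diene, mixture of planar diastereomers) | C=C[C@@](C)(O)CC[C@H]1[C@H](C(=C)CC=C)CO[C@@]1(/C=C/C=C(C)C)COC(=O)CCCCCCCCCCCCCCC.[Fe].[C-]#[O+].[C-]#[O+].[C-]#[O+]
F6 | step 16 | tricarbonyliron complex of 26 (η4 on the side-chain diene) | C=C1C/C=C\[C@@](C)(O)CC[C@H]2[C@H]1CO[C@@]2(/C=C/C=C(C)C)COC(=O)CCCCCCCCCCCCCCC.[Fe].[C-]#[O+].[C-]#[O+].[C-]#[O+]
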